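Numbering the chain from the lactone carbonyl (C1; lactone carbinol C7, cyclopropane C8–C10, carbinols C11 and C14), everything rests on the C10–C11 bond. The key step exploits the (E)-2-ene-1,4-diol unit C11–C14 next to the cyclopropane ring: a cyclopropylboronate that already carries the eight-membered lactone and a lithiated (E)-iodovinyl trans-epoxide give a boron ate complex, whose vinylogous 1,2-metallate shift moves the cyclopropyl carbon from boron to C11 as the oxirane opens in SN2′ fashion. One operation forms C10–C11, sets C11 by chirality transfer, creates the C12=C13 E-alkene and releases the C14 oxygen; oxidation of the allylboronate then gives the C11 hydroxyl.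

Key step: step 11

Assumption: 1, 2, 5 and 9 are taken as commercial; if 1 is not in stock it is one acid hydrolysis from its commercial diethyl acetal. Bpin (pinacolboryl) = 4,4,5,5-tetramethyl-1,3,2-dioxaborolan-2-yl.

Step 1
Reactants: 1 (2E)-3-(pinacolboryl)prop-2-enal; 2 allyltributylstannane
Product: 3 (1E,3R)-1-(pinacolboryl)hexa-1,5-dien-3-ol
Conditions: (R)-BINOL (20 mol%), Ti(OiPr)4 (10 mol%), 4 Å MS, CH2Cl2, −20 °C; aq. NaHCO3
Reagents that add atoms: none
Why: Keck asymmetric allylation, in which the (R)-BINOL/Ti(OiPr)4 Lewis acid should direct Re-face 1,2-addition of the allylstannane to the enal and so set C7 as R by reagent control, under neutral conditions that leave the alkenyl C–B bond intact.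

Step 2
Reactants: 3 (1E,3R)-1-(pinacolboryl)hexa-1,5-dien-3-ol
Product: 4 (1R)-1-[(1R,2R)-2-(pinacolboryl)cyclopropyl]but-3-en-1-ol
Conditions: Et2Zn (2.2 equiv), CH2I2 (2.2 equiv), CH2Cl2, −10 → 0 °C
Reagents that add atoms: diiodomethane ICI
Why: Hydroxyl-directed Simmons–Smith cyclopropanation (Furukawa reagent), in which the zinc alkoxide should deliver CH2 to the allylic alkene on the face syn to oxygen in the conformer with C7–H eclipsing the alkene, setting C8 and C10 (trans from the E-alkene) and reacting ahead of the homoallylic vinyl group.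

Step 3
Reactants: 4 (1R)-1-[(1R,2R)-2-(pinacolboryl)cyclopropyl]but-3-en-1-ol; 5 pent-4-enoic acid
Product: 6 (1R)-1-[(1R,2R)-2-(pinacolboryl)cyclopropyl]but-3-en-1-yl pent-4-enoate
Conditions: DCC, DMAP (cat.), CH2Cl2, 0 °C → rt
Reagents that add atoms: none
Why: Steglich esterification of the secondary alcohol, which touches no stereocentre and leaves the boronate untouched.

Step 4
Reactants: 6 (1R)-1-[(1R,2R)-2-(pinacolboryl)cyclopropyl]but-3-en-1-yl pent-4-enoate
Product: 7 (5Z,8R)-8-[(1R,2R)-2-(pinacolboryl)cyclopropyl]-3,4,7,8-tetrahydro-2H-oxocin-2-one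
Conditions: second-generation Grubbs catalyst (5 mol%), CH2Cl2 (1 mM), 40 °C
Reagents that add atoms: none
Why: Ring-closing metathesis of the two terminal alkenes should give the eight-membered Z-lactone with loss of ethene, the branched secondary ester favouring the folded conformer and the cyclopropylboronate staying inert.

Step 5
Reactants: 7 (5Z,8R)-8-[(1R,2R)-2-(pinacolboryl)cyclopropyl]-3,4,7,8-tetrahydro-2H-oxocin-2-one
Product: 8 (8R)-8-[(1R,2R)-2-(pinacolboryl)cyclopropyl]oxocan-2-one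
Conditions: H2 (1 atm), Pd/C, EtOAc, rt
Reagents that add atoms: none
Why: Heterogeneous catalytic hydrogenation should saturate the isolated cis-alkene, while the unactivated cyclopropane and the C–B bond are not hydrogenolysed under these mild conditions.

Step 6
Reactants: 9 (3Z,6Z)-nona-3,6-dien-1-ol
Product: 11 ethyl (2E,5Z,8Z)-undeca-2,5,8-trienoate, via dienal 10 (not isolated)
Conditions: Dess–Martin periodinane, pyridine, CH2Cl2, 0 °C; then Ph3P=CHCO2Et, 0 °C → rt
Reagents that add atoms: ethyl (triphenylphosphoranylidene)acetate CCOC(=O)C=P(c1ccccc1)(c1ccccc1)c1ccccc1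
Why: Dess–Martin oxidation followed in the same flask by Wittig olefination with the stabilised ylide should trap the isomerisation-prone β,γ-unsaturated aldehyde as the E-enoate.

Step 7
Reactants: 11 ethyl (2E,5Z,8Z)-undeca-2,5,8-trienoate
Product: 12 (2E,5Z,8Z)-undeca-2,5,8-trien-1-ol
Conditions: iBu2AlH (2.2 equiv), CH2Cl2, −78 °C; aq. potassium sodium tartrate
Reagents that add atoms: none
Why: Hydride 1,2-reduction of the enoate should give the allylic alcohol without touching the skipped Z,Z-diene.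

Step 8
Reactants: 12 (2E,5Z,8Z)-undeca-2,5,8-trien-1-ol
Product: 13 [(2S,3S)-3-[(2Z,5Z)-octa-2,5-dien-1-yl]oxiran-2-yl]methanol
Conditions: Ti(OiPr)4 (10 mol%), L-(+)-diethyl tartrate (12 mol%), tBuOOH, 4 Å MS, CH2Cl2, −20 °C
Reagents that add atoms: tert-butyl hydroperoxide CC(C)(C)OO
Why: Sharpless asymmetric epoxidation should oxidise only the allylic alkene and set C13 and C14 as (S,S) by reagent control of the L-tartrate.

Step 9
Reactants: 13 [(2S,3S)-3-[(2Z,5Z)-octa-2,5-dien-1-yl]oxiran-2-yl]methanol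
Product: 14 (2R,3S)-3-[(2Z,5Z)-octa-2,5-dien-1-yl]oxirane-2-carbaldehyde
Conditions: Dess–Martin periodinane, pyridine, CH2Cl2, 0 °C
Reagents that add atoms: none
Why: Buffered Dess–Martin oxidation should give the epoxy aldehyde without epimerisation or epoxide opening (the descriptor at C13 changes only through the priority rules).

Step 10
Reactants: 14 (2R,3S)-3-[(2Z,5Z)-octa-2,5-dien-1-yl]oxirane-2-carbaldehyde
Product: 15 (2S,3S)-2-[(E)-2-iodoethenyl]-3-[(2Z,5Z)-octa-2,5-dien-1-yl]oxirane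
Conditions: CrCl2, CHI3, THF, 0 °C
Reagents that add atoms: iodoform IC(I)I
Why: Takai olefination should convert the aldehyde into the (E)-iodoalkene (C11) through the geminal dichromium reagent, with the epoxide untouched.

Step 11
Reactants: 15 (2S,3S)-2-[(E)-2-iodoethenyl]-3-[(2Z,5Z)-octa-2,5-dien-1-yl]oxirane; 8 (8R)-8-[(1R,2R)-2-(pinacolboryl)cyclopropyl]oxocan-2-one
Product: 20 (8R)-8-[(1R,2R)-2-[(1R,2E,4S,6Z,9Z)-1,4-dihydroxydodeca-2,6,9-trien-1-yl]cyclopropyl]oxocan-2-one, via alkenyllithium 16 (not isolated), via lithium boronate complex 17 (not isolated), via silylated allylboronate 18 (not isolated), via C14 trimethylsilyl ether 19 (not isolated)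
Conditions: 15, tBuLi (2.0 equiv), Et2O, −78 °C; cannulate into 8 (1.1 equiv), THF, −95 °C; Me3SiOTf (1.2 equiv), −78 → 0 °C; 30% H2O2, aq. NaHCO3, 0 °C; 10% aq. citric acid
Reagents that add atoms: hydrogen peroxide OO
Why: Proposed new method: alkenyllithium 16 should add to the boron of 8 far faster than to the lactone, and silylation of the oxirane oxygen of ate complex 17 should trigger a vinylogous 1,2-metallate rearrangement in which cyclopropyl carbon C10 migrates with retention from boron to C11 while the C11=C12 π bond shifts to C12=C13 and the allylic C13–O bond breaks (SN2′), giving allylboronate 18; no ring is closed. The closest known reaction types are the SN2′-type 1,2-metallate rearrangement of γ-chloroalkenyl boronate complexes to α-substituted allylboronates and the silyl-triflate-promoted ring-opening 1,2-migration of boronate complexes made from lithiated epoxides. The new stereocentre C11 is controlled by C13 of the epoxide: migration anti to the leaving oxygen in the s-trans conformer (C14 anti to C11) of the (E)-alkenyl (13S,14S)-epoxide places the cyclopropyl so that stereoretentive C–B oxidation gives 11R, while C14 (S) keeps its C–O bond and C10 keeps its configuration. The step needs anti over syn SN2′ selectivity (secured by overlap of the C13–O bond with the π system opposite the migrating group), E over Z alkene geometry (secured by the s-trans conformer, which is free of allylic 1,3-strain) and boron over lactone chemoselectivity (secured by inverse addition at −95 °C). Buffered H2O2 should then oxidise 18 to 19 without allylic shift, and the mild acid work-up should remove the silyl group to give 20.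

Compound list
1 | (2E)-3-(4,4,5,5-tetramethyl-1,3,2-dioxaborolan-2-yl)prop-2-enal (3-boronoacrolein pinacolate) | O=C/C=C/B1OC(C)(C)C(C)(C)O1 | starting material
2 | allyltributylstannane | C=CC[Sn](CCCC)(CCCC)CCCC | starting material
3 | (1E,3R)-1-(pinacolboryl)hexa-1,5-dien-3-ol | CC1(C)OB(OC1(C)C)/C=C/[C@H](O)CC=C | intermediate
4 | (1R)-1-[(1R,2R)-2-(pinacolboryl)cyclopropyl]but-3-en-1-ol | CC1(C)OB(OC1(C)C)[C@@H]2C[C@H]2[C@H](O)CC=C | intermediate
5 | pent-4-enoic acid | C=CCCC(O)=O | starting material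
6 | (1R)-1-[(1R,2R)-2-(pinacolboryl)cyclopropyl]but-3-en-1-yl pent-4-enoate | CC1(C)OB(OC1(C)C)[C@@H]2C[C@H]2[C@H](OC(=O)CCC=C)CC=C | intermediate
7 | (5Z,8R)-8-[(1R,2R)-2-(pinacolboryl)cyclopropyl]-3,4,7,8-tetrahydro-2H-oxocin-2-one | CC1(C)OB(OC1(C)C)[C@@H]2C[C@H]2[C@H]3C/C=C\CCC(=O)O3 | intermediate
8 | (8R)-8-[(1R,2R)-2-(pinacolboryl)cyclopropyl]oxocan-2-one | CC1(C)OB(OC1(C)C)[C@@H]2C[C@H]2[C@H]3CCCCCC(=O)O3 | intermediate
9 | (3Z,6Z)-nona-3,6-dien-1-ol | CC/C=C\C/C=C\CCO | starting material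
10 | (3Z,6Z)-nona-3,6-dienal | CC/C=C\C/C=C\CC=O | intermediate
11 | ethyl (2E,5Z,8Z)-undeca-2,5,8-trienoate | CC/C=C\C/C=C\C/C=C/C(=O)OCC | intermediate
12 | (2E,5Z,8Z)-undeca-2,5,8-trien-1-ol | CC/C=C\C/C=C\C/C=C/CO | intermediate
13 | [(2S,3S)-3-[(2Z,5Z)-octa-2,5-dien-1-yl]oxiran-2-yl]methanol | CC/C=C\C/C=C\C[C@@H]1O[C@H]1CO | intermediate
14 | (2R,3S)-3-[(2Z,5Z)-octa-2,5-dien-1-yl]oxirane-2-carbaldehyde | CC/C=C\C/C=C\C[C@@H]1O[C@H]1C=O | intermediate
15 | (2S,3S)-2-[(E)-2-iodoethenyl]-3-[(2Z,5Z)-octa-2,5-dien-1-yl]oxirane | CC/C=C\C/C=C\C[C@@H]1O[C@H]1/C=C/I | intermediate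
16 | [(E)-2-[(2S,3S)-3-[(2Z,5Z)-octa-2,5-dien-1-yl]oxiran-2-yl]ethenyl]lithium | CC/C=C\C/C=C\C[C@@H]1O[C@H]1/C=C/[Li] | intermediate
17 | lithium {(1R,2R)-2-[(2R)-8-oxooxocan-2-yl]cyclopropyl}{(E)-2-[(2S,3S)-3-[(2Z,5Z)-octa-2,5-dien-1-yl]oxiran-2-yl]ethenyl}(pinacolato)borate | [Li+].CC/C=C\C/C=C\C[C@@H]1O[C@H]1/C=C/[B-]2(OC(C)(C)C(C)(C)O2)[C@@H]3C[C@H]3[C@H]4CCCCCC(=O)O4 | intermediate
18 | (8R)-8-[(1R,2S)-2-[(1R,2E,4S,6Z,9Z)-1-(pinacolboryl)-4-(trimethylsilyloxy)dodeca-2,6,9-trien-1-yl]cyclopropyl]oxocan-2-one | CC/C=C\C/C=C\C[C@H](O[Si](C)(C)C)/C=C/[C@@H](B1OC(C)(C)C(C)(C)O1)[C@@H]2C[C@H]2[C@H]3CCCCCC(=O)O3 | intermediate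
19 | (8R)-8-[(1R,2R)-2-[(1R,2E,4S,6Z,9Z)-1-hydroxy-4-(trimethylsilyloxy)dodeca-2,6,9-trien-1-yl]cyclopropyl]oxocan-2-one | CC/C=C\C/C=C\C[C@H](O[Si](C)(C)C)/C=C/[C@@H](O)[C@@H]1C[C@H]1[C@H]1CCCCCC(=O)O1 | intermediate
20 | (8R)-8-[(1R,2R)-2-[(1R,2E,4S,6Z,9Z)-1,4-dihydroxydodeca-2,6,9-trien-1-yl]cyclopropyl]oxocan-2-one | CC/C=C\C/C=C\C[C@H](O)/C=C/[C@@H](O)[C@@H]1C[C@H]1[C@H]1CCCCCC(=O)O1 | target

Total step count: 11. Longest linear sequence: 6 steps (steps 1–5 then 11, or steps 6–10 then 11).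

Steps most likely to fail

Step 11. The ate complex may fail to rearrange, the silyl triflate may attack a pinacol oxygen instead of the oxirane, the alkenyllithium may add to the lactone, or migration may occur syn to the leaving oxygen. The fallback makes the C10–C11 bond by known cross-coupling chemistry and sets out from 14 and 8. Stork–Zhao olefination of 14 (Ph3PCH2I iodide, NaN(SiMe3)2, THF/DMPU, −78 °C) would give (2S,3S)-2-[(Z)-2-iodoethenyl]-3-[(2Z,5Z)-octa-2,5-dien-1-yl]oxirane F1. Stereoretentive Suzuki–Miyaura coupling of F1 with 8 (PdCl2(dppf), K3PO4, toluene/H2O) would give (8R)-8-[(1R,2S)-2-[(Z)-2-[(2S,3S)-3-[(2Z,5Z)-octa-2,5-dien-1-yl]oxiran-2-yl]ethenyl]cyclopropyl]oxocan-2-one F2. Copper-catalysed anti-SN2′ borylation of this allylic epoxide (CuCl, Xantphos, NaOtBu, B2pin2, MeOH, THF), a known reaction type, would give (8R)-8-[(1R,2S)-2-[(1R,2E,4S,6Z,9Z)-4-hydroxy-1-(pinacolboryl)dodeca-2,6,9-trien-1-yl]cyclopropyl]oxocan-2-one F3. The Z-alkene compensates for the exchanged roles of carbon and boron, so C11 should again be R. Buffered H2O2 oxidation of F3 would come back to the route at 20.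

Step 4. Oligomerisation may outrun closure of the eight-membered ring. The fallback closes the ring through the C–O bond and sets out from 4 and 5. Cross-metathesis of 4 with 5 (second-generation Grubbs catalyst, CH2Cl2, 40 °C) would give (4E,7R)-7-hydroxy-7-[(1R,2R)-2-(pinacolboryl)cyclopropyl]hept-4-enoic acid F4. Hydrogenation (H2, Pd/C) would give (7R)-7-hydroxy-7-[(1R,2R)-2-(pinacolboryl)cyclopropyl]heptanoic acid F5. Shiina macrolactonisation of F5 (2-methyl-6-nitrobenzoic anhydride, DMAP, Et3N, slow addition at high dilution) would come back to the route at 8.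

Step 2. The zinc carbenoid may also cyclopropanate the homoallylic vinyl group, or facial selectivity may be incomplete. The fallback builds the cyclopropane before the terminal alkene exists and sets out from 1. Luche reduction (NaBH4, CeCl3·7H2O, MeOH) would give (2E)-3-(pinacolboryl)prop-2-en-1-ol F6. Ligand-controlled asymmetric Simmons–Smith cyclopropanation (Zn(CH2I)2 with (4S,5S)-2-butyl-N,N,N′,N′-tetramethyl-1,3,2-dioxaborolane-4,5-dicarboxamide, CH2Cl2) would give [(1R,2R)-2-(pinacolboryl)cyclopropyl]methanol F7. Dess–Martin oxidation would give (1R,2R)-2-(pinacolboryl)cyclopropane-1-carbaldehyde F8. Keck allylation of F8 with 2 ((R)-BINOL, Ti(OiPr)4) would set C7 by reagent control and come back to the route at 4.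

Further compounds
F1 | step 11 | (2S,3S)-2-[(Z)-2-iodoethenyl]-3-[(2Z,5Z)-octa-2,5-dien-1-yl]oxirane | CC/C=C\C/C=C\C[C@@H]1O[C@H]1/C=C\I
F2 | step 11 | (8R)-8-[(1R,2S)-2-[(Z)-2-[(2S,3S)-3-[(2Z,5Z)-octa-2,5-dien-1-yl]oxiran-2-yl]ethenyl]cyclopropyl]oxocan-2-one | CC/C=C\C/C=C\C[C@@H]1O[C@H]1/C=C\[C@@H]2C[C@H]2[C@H]3CCCCCC(=O)O3
F3 | step 11 | (8R)-8-[(1R,2S)-2-[(1R,2E,4S,6Z,9Z)-4-hydroxy-1-(pinacolboryl)dodeca-2,6,9-trien-1-yl]cyclopropyl]oxocan-2-one | CC/C=C\C/C=C\C[C@H](O)/C=C/[C@@H](B1OC(C)(C)C(C)(C)O1)[C@@H]2C[C@H]2[C@H]3CCCCCC(=O)O3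
F4 | step 4 | (4E,7R)-7-hydroxy-7-[(1R,2R)-2-(pinacolboryl)cyclopropyl]hept-4-enoic acid | CC1(C)OB(OC1(C)C)[C@@H]2C[C@H]2[C@H](O)C/C=C/CCC(O)=O
F5 | step 4 | (7R)-7-hydroxy-7-[(1R,2R)-2-(pinacolboryl)cyclopropyl]heptanoic acid | CC1(C)OB(OC1(C)C)[C@@H]2C[C@H]2[C@H](O)CCCCCC(O)=O
F6 | step 2 | (2E)-3-(pinacolboryl)prop-2-en-1-ol | CC1(C)OB(OC1(C)C)/C=C/CO
F7 | step 2 | [(1R,2R)-2-(pinacolboryl)cyclopropyl]methanol | CC1(C)OB(OC1(C)C)[C@@H]2C[C@H]2CO
F8 | step 2 | (1R,2R)-2-(pinacolboryl)cyclopropane-1-carbaldehyde | CC1(C)OB(OC1(C)C)[C@@H]2C[C@H]2C=O
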